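(The readings stem from a simulated flask for substances that don't exist; the scatter is artificial.)

The coupling partner was held at one charge in the amber, ochre and red runs, and we suspect that it is what stops them.

| flask | starting material | second substrate | coupling partner | free catalyst | remark | time |
|---|---|---|---|---|---|---|
| amber | 0.020 M | 10 mM | 0.020 M | 10 µM | run made earlier |  |
| ochre | 0.020 M | 6.7 mM | 0.020 M | 10 µM | run made earlier |  |
| red | 0.020 M | 15 mM | 0.020 M | 10 µM | run made earlier |  |
| gamma | 0.020 M (fed, over 10 min) | 10.0 mM | 0.0200 M | 10 µM | all else is in the flask from the start; the feed brings no volume worth counting | 25 min |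
| beta | 0.020 M | 10.0 mM | 0.0200 M | 10 µM | everything together at the start | 25 min |
| eta | 0.020 M | 10.0 mM | 0.0200 M (fed, over 10 min) | 10 µM | all else is in the flask from the start; the feed brings no volume worth counting | 25 min |

- amber (time / min: side product / %, target / %): 1.00: 6.6, 4.3; 3.00: 21.7, 0.6; 5.00: 31.7, 0; 8.00: 37.8, 1.6; 12.0: 44.4, 0; 15.0: 44.3, 0.9
- ochre (time / min: side product / %, target / %): 5.00: 31.4, 0.8; 10.0: 40.5, 1.3; 15.0: 45.1, 0.7; 20.0: 46.9, 0; 25.0: 51.0, 0.8; 30.0: 51.9, 2.4
- red (time / min: side product / %, target / %): 5.00: 29.0, 0; 10.0: 37.7, 0.3; 15.0: 42.8, 0; 20.0: 46.2, 0; 25.0: 48.0, 0; 30.0: 47.7, 2.0

(standard deviation of a reading: 1 percentage point)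

- percentages count the starting material that a species holds: one side product counts as two

- the flask with the highest amount of side product, in percent of the starting material charged ("all alike" if they lie within 1.5 percentage points) (gamma / beta / eta / all alike)
- final side product, as a percentage of the starting material charged, in gamma
- final side product, as a percentage of the starting material charged, in beta
- final side product, as a percentage of the starting material charged, in eta

Side product reads 31.4% in ochre and 29.0% in red at 5.00 min, so we set the second substrate aside. Ochre gains 31.4% in its first 5.00 min and 0.9 percentage points in its last 5.00 min, while 45.7% of the starting material stands outside side product and target.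

Target shows at 4.3% at 1.00 min in amber and then fades, so we take it as the precursor: each side product holds two starting material units and one coupling partner. We therefore carry the partner share, the fraction of the coupling partner charge that stands in side product, which ochre puts at 25.9% by 30.0 min, about a quarter.

Now divide one rate by the other so that time drops out. If the productive route goes with [coupling partner] and a loss goes with its square, the ratio of productive route to loss rises as [coupling partner] falls. By our reckoning, feeding the partner over 10 min raises its share, so eta stands above beta. Feeding the starting material delivers on average 0.0100 M over 10 min, less than the 0.020 M that beta holds at the start, so by our reckoning gamma stands below beta.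

The forecast gave 33% for gamma, 50% for beta and 50% for eta, with beta highest, and on eta it differs from us: “If it is a bystander, eta matches beta at about 50%”.

The flasks give 30.1% in gamma, 48.7% in beta and 60.6% in eta, the most.

    2 coupling partner → self-condensation product (k = 0.262 M⁻¹ s⁻¹)
    starting material + target → side product (k = 2.21 M⁻¹ s⁻¹)
    coupling partner + catalyst intermediate A → free catalyst + target (k = 213 M⁻¹ s⁻¹)
    starting material → decomposition product (k = 1.32 × 10⁻⁶ s⁻¹)
    starting material + free catalyst ⇌ catalyst intermediate A (K = 150 M⁻¹, k = 3440 M⁻¹ s⁻¹)
    coupling partner + catalyst intermediate B → free catalyst + second product (k = 197 M⁻¹ s⁻¹)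
    second substrate + free catalyst ⇌ catalyst intermediate B (K = 42.0 M⁻¹, k = 571 M⁻¹ s⁻¹)

As partner share, eta holds 30.3% and beta 24.4%. In beta the coupling partner is the limiting reagent, down to 1.59% of its charge at 25.0 min, with self-condensation product at 0.00700 M, which holds 70.0% of that charge. Take a further flask like gamma but charged with 0.080 M of starting material: it gives 11.8% side product, a partner share of 23.6%, against 15.1% in gamma and the 25.9% read from ochre.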